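## The problem

The target 12 is a 2H-chromene. A benzene ring is fused to a pyran ring across C4a–C8a, with a C3=C4 double bond, an acetyl group at C6 and a hydroxyl at C7. C2 carries a methyl group and a CH2O arm acylated by (E)-ferulic acid.

C2 is the only stereocentre. It is quaternary and (R), and its two carbon substituents (CH3 and CH2O-acyl) differ little close to the centre. No other stereogenic element exists that could relay selectivity, so the configuration must come from a catalyst, a reagent, the chiral pool or a resolution.

O1 lies para to the acetyl group and C4a para to the 7-hydroxyl. This is the "linear" fusion, which condensations of 4-acylresorcinols with enals do not favour because they react at the carbon between the two hydroxyls. The C4a–C4 bond is therefore best present from the start.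

The sensitive points are:
- the tertiary, allylic O1–C2 bond, where 6π ring opening by light or heat, or ionisation by strong acid, would racemise C2;
- the ferulate ester, which is base-labile and has a light-sensitive E double bond;
- two phenols, one of them chelated to the enolisable acetyl group.

The enabling feature is that O1, C8a, C4a and C4 are the four atoms of an ortho-quinone methide heterodiene, while C2–C3 maps onto a 1,1-disubstituted alkene that already bears both C2 substituents. The acetyl group para to O1 sharpens the electrophilicity of that heterodiene and ties up the neighbouring hydroxyl by hydrogen bonding.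

## Retrosynthesis

**12 to 11.** The last cut is the O–Si bond on the guaiacol oxygen, taking 12 back to silyl ether 11. Only this hydroxyl is masked. The 7-hydroxyl is hydrogen-bonded to the acetyl carbonyl and poorly nucleophilic, whereas the free guaiacol hydroxyl would add to cationic intermediates and activate its ring towards Friedel–Crafts attack. A silyl ether is preferred to a benzyl or acyl group because hydrogenolysis and basic hydrolysis are both ruled out by the alkenes and the ester. The forward step only has to stay close to neutral.

**11 to 10.** The C3=C4 double bond is traced back to methanol added across it, giving 4-methoxychroman 10 (either C4 epimer). This is preferred to dehydrating a 3-ol or to carrying a preformed Z-alkene, because a C4 alkoxy group is what quinone methide formation from an aldehyde acetal leaves behind. C4 is benzylic, ortho to O1 and para to the 7-hydroxyl, so it ionises under mild acid, and C3 is the only carbon that can then lose a proton. The precursor is no smaller, but its C4 is a centre that a cycloaddition can create. The forward step must eliminate without ionising the O1–C2 bond.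

**10 to 4 and 8.** Two bonds of the pyran ring are cut, C3–C4 and O1–C2. This gives aldehyde 4 (reacting as its dimethyl acetal 9, formed in the flask) and methallyl ester 8. Cutting only O1–C2 or only C8a–O1 would leave the whole C2–C3–C4 chain on the arene and require the quaternary centre to be made beforehand in a linear sequence. The double cut divides the molecule into a nine-carbon arene and the complete ester side chain, and it creates C2 from a prochiral alkene in the ring-forming step. The forward reaction has three requirements:
- O1 must bond to the substituted alkene carbon, which cation stability secures.
- The cationic heterodiene must prefer the isolated alkene to the cinnamate double bond and to both arenes, which their conjugation with carbonyl groups secures.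
- One alkene face must be chosen, which only a chiral acid can do. This is the unproven part, and a racemic route with resolution is held in reserve.

**8 to 7 to 5 and 6.** Ester 8 is cut at the O–Si bond to phenol 7, then at the alkyl C–O bond of the ester to ferulic acid 5 and methallyl chloride 6. Cutting the alkyl–oxygen bond rather than the acyl–oxygen bond avoids activating the acid beside its free phenol. A weak base ionises only the carboxylic acid, which then displaces the allylic chloride. Both precursors are commodity chemicals. The forward steps need chemoselectivity between carboxylate and phenol and must keep the E alkene.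

**4 to 2 to 1.** Aldehyde 4 is cut at the aryl–acetyl bond to bromide 2 and a two-carbon acetyl anion equivalent (cross-coupling through enol ether 3). Bromide 2 is cut at the C–Br bond to 2,4-dihydroxybenzaldehyde 1. The cross-coupling ties the position of the acetyl group to that of the halogen, which electrophilic bromination places para to the 2-hydroxyl and ortho to the 4-hydroxyl. The reverse order, formylating a 4-acylresorcinol, is avoided because such electrophiles tend to enter between the two hydroxyls or attack the acetyl group. Direct Friedel–Crafts acetylation of 1 exposes a free aldehyde to hot Lewis acid and is kept only as a reserve. The forward steps must tolerate two free phenols and an aldehyde, which a base-free tin coupling does.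

## Roads not taken

**Alternative 1:** The bond cut is C3–C4. C2, C3 and the hydroxymethyl carbon are held in a 3-methyloxetane bound to the phenol oxygen, and C4 is a benzylic CH2 carrying an enantiopure para-tolylsulfinyl group (substrate A2, of the appropriate handedness at sulfur to give the (2R) product). LiN(iPr)2 would deprotonate C4 and, with BF3·OEt2 activating the oxetane, the carbanion would open one of the two diastereotopic ring CH2 groups (6-exo-tet). This closes the pyran ring and frees the hydroxymethyl group, giving sulfinylchroman A1.
- Merits: The sulfinyl group is both control element and later leaving group, since thermal syn-elimination gives C3=C4 without acid. The hydroxymethyl group emerges free for esterification. A1 forms as diastereomers, so imperfect selectivity could be corrected by ordinary separation. The chosen plan cannot do this and has to set a chiral-phase resolution against it.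
- Weak points: Selection between diastereotopic CH2 groups by a stereocentre at sulfur, relayed through C4, has no close precedent, so the stereo-determining step is as untested as the chosen one. A lithium amide beside an aryl bromide invites aryne formation and halogen migration, and it is consumed by BF3. The bromine of A1 must still become the acetyl group, the methoxymethyl ether must be removed by acid on the finished chromene, and the ferulate must still be attached. A2 itself needs a tertiary aryl ether on the oxetane and a sulfoxide of defined configuration.
- Comparison: The route is linear and, by estimate, about twice as long as the seven steps proposed here, without being more certain in its key step.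

**Alternative 2:** The bond cut is O1–C2 alone. In epoxy alcohol A4, whose two stereocentres a Sharpless asymmetric epoxidation would set, camphorsulfonic acid would activate the epoxide and the phenol oxygen would attack the tertiary carbon with inversion, giving chroman-3-ol A3.
- Merits: The absolute configuration comes from one of the most reliable asymmetric reactions known. In this respect the route is better than the chosen plan, which can offer only brevity and a resolution reserve.
- Weak points: Acid opening at a tertiary carbon has SN1 character, so inversion may not be clean, and the adjacent CH2OH destabilises the cation so that 5-exo attack at C3 (a dihydrobenzofuran) competes. The side chain must be attached at the ring carbon para to the 2-hydroxyl, against the innate preference of 4-acylresorcinols, which forces a halide and cross-coupling detour with phenol protection. A3 has a primary and a secondary alcohol, two phenols and a ketone. The non-benzylic 3-hydroxyl must be activated and eliminated towards C4, and the primary alcohol acylated selectively.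
- Comparison: The route is stronger in stereochemical certainty but much heavier in steps, arene regiocontrol and protecting-group traffic. The chosen plan obtains the C3=C4 bond from a benzylic leaving group that the ring-forming step installs for free.

**Alternative 3:** The bond cut is C8a–O1. In A6, a Z-styrene with fluorine at the future C8a and a chiral-pool tertiary alcohol at the future C2, KN(SiMe3)2 would form the alkoxide, which displaces fluoride para to the acetyl group to give the protected chromene A5.
- Merits: The stereocentre is bought, and its C–O bond is neither made nor broken in the ring closure. The C3=C4 bond is already present, so no late elimination is needed. Nucleophilic aromatic substitution activated by a para-acyl group is a dependable reaction type. Of all four plans this is the most certain to give enantiopure material, and that advantage is real.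
- Weak points: The Z geometry must be created by semi-hydrogenation of a triple bond and kept. The strong base can enolise the methyl ketone, which causes aldol side reactions and weakens the activation. Two protecting groups must be removed late, one oxidatively beside an electron-rich chromene and one by acid on the chromene. The ferulate is attached only at the end.
- Comparison: The route is linear and, by estimate, about a dozen steps. The chosen plan sets against its certainty a seven-step convergent route in which both halves are joined as the ring forms, with a resolution in reserve if catalyst control fails.

Key step: step 5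

Assumption: the stereocentre of the target is read as (2R); the sense of induction of the chiral acid cannot be predicted, so the catalyst in step 5 is whichever antipode delivers (2R), both being equally accessible.

## Route

Step 1
Reactants: 1 2,4-dihydroxybenzaldehyde
Product: 2 5-bromo-2,4-dihydroxybenzaldehyde
Conditions: Br2 (1.0 equiv), AcOH, 15–20 °C
Reagents that add atoms: bromine, BrBr
Why: Electrophilic aromatic bromination; C5 is para to the 2-hydroxyl and ortho to the 4-hydroxyl and less hindered than C3 between the two hydroxyls, and one equivalent of bromine at ambient temperature should limit dibromination.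

Step 2
Reactants: 2 5-bromo-2,4-dihydroxybenzaldehyde
Product: 4 5-acetyl-2,4-dihydroxybenzaldehyde, via enol ether 3 (not isolated)
Conditions: tributyl(1-ethoxyvinyl)stannane (1.5 equiv), Pd(PPh3)4 (5 mol%), 1,4-dioxane, 100 °C; then 2 M HCl, THF, rt
Reagents that add atoms: tributyl(1-ethoxyvinyl)stannane, CCCC[Sn](CCCC)(CCCC)C(=C)OCC; water, O
Why: Migita–Kosugi–Stille coupling of an aryl bromide with an α-alkoxyvinylstannane as acetyl anion equivalent, then acid hydrolysis of the enol ether; no base is needed, so the free phenols and the aldehyde are spectators, and the position of the acetyl group is fixed by the bromide.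

Step 3
Reactants: 5 ferulic acid, (E)-3-(4-hydroxy-3-methoxyphenyl)prop-2-enoic acid; 6 3-chloro-2-methylprop-1-ene
Product: 7 2-methylprop-2-en-1-yl (E)-3-(4-hydroxy-3-methoxyphenyl)prop-2-enoate (2-methylallyl ferulate)
Conditions: KHCO3 (1.2 equiv), NaI (10 mol%), DMF, 50 °C
Reagents that add atoms: none
Why: SN2 O-alkylation of the carboxylate, sped up by iodide exchange on the allylic chloride; bicarbonate deprotonates the carboxylic acid but not the phenol, so the ester should form without aryl ether formation and without touching the E double bond.

Step 4
Reactants: 7 2-methylallyl ferulate
Product: 8 2-methylprop-2-en-1-yl (E)-3-[4-(tert-butyldimethylsilyloxy)-3-methoxyphenyl]prop-2-enoate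
Conditions: TBSCl (1.2 equiv), imidazole (2.5 equiv), DMF, rt
Reagents that add atoms: tert-butyldimethylsilyl chloride, CC(C)(C)[Si](C)(C)Cl
Why: Imidazole-promoted silylation of a phenol; the silyl ether removes the acidic, nucleophilic guaiacol hydroxyl before the cationic key step and is cleaved by fluoride at the end.

Step 5
Reactants: 4 5-acetyl-2,4-dihydroxybenzaldehyde; 8 2-methylallyl O-silyl ferulate (1.5 equiv)
Product: 10 [(2R)-6-acetyl-7-hydroxy-4-methoxy-2-methyl-3,4-dihydro-2H-chromen-2-yl]methyl (E)-3-[4-(tert-butyldimethylsilyloxy)-3-methoxyphenyl]prop-2-enoate as a mixture of C4 epimers, via dimethyl acetal 9 (not isolated)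
Conditions: HC(OMe)3 (1.5 equiv), IDPi acid (5 mol%, its enantiomer chosen for (2R)-10; imidodiphosphorimidate built from two homochiral 3,3'-bis[3,5-bis(trifluoromethyl)phenyl]-1,1'-bi-2-naphthol units with N-trifluoromethanesulfonyl groups on phosphorus), 5 Å MS, CH2Cl2, −40 to 0 °C
Reagents that add atoms: trimethyl orthoformate, COC(OC)OC
Why: Proposed new method: the confined chiral acid turns 4 and the orthoformate into acetal 9 and ionises it to an ion pair of the chiral anion with an aryl(methoxy)carbenium ion, which is the O-protonated form of a 4-methoxy ortho-quinone methide and is made more electrophilic by the acetyl group para to O1; the terminal CH2 of the alkene of 8 attacks C4 (C3–C4 bond) and the developing tertiary cation at C2 is taken up by the phenolic O1 (O1–C2 bond) in an asynchronous inverse-electron-demand hetero-Diels–Alder reaction. The closest known reaction types are the acid-promoted three-component [4+2] cycloaddition of salicylaldehydes, trimethyl orthoformate and alkenes (racemic, for example with Sc(OTf)3) and chiral Brønsted acid-catalysed ortho-quinone methide cycloadditions with styrenes, enol ethers and tethered alkenes; enantiocontrol with an unactivated 1,1-dialkyl alkene has not been shown. The pyran ring closes in a [4+2] mode, four ring atoms (O1, C8a, C4a, C4) from the heterodiene and two (C2, C3) from the alkene, the second bond being the capture of the C2 cation by O1. The C2 stereocentre is set by the catalyst alone, which must tell the alkene faces apart through the size difference between the methyl group and the long acyloxymethyl arm inside its pocket, possibly helped by a hydrogen bond to the ester carbonyl. C4 forms without control as both epimers, which is harmless because step 6 erases it. The orientation is the Markovnikov one, O1 going to the carbon that best carries positive charge. Chemoselectivity rests on the hydrogen bond between the acetyl group and its neighbouring hydroxyl, on the deactivation of both arenes towards Friedel–Crafts attack by their conjugated carbonyl groups, and on the poor nucleophilicity of the cinnamate double bond.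

Step 6
Reactants: 10 (2R)-4-methoxychroman silyl ferulate (both C4 epimers)
Product: 11 [(2R)-6-acetyl-7-hydroxy-2-methyl-2H-chromen-2-yl]methyl (E)-3-[4-(tert-butyldimethylsilyloxy)-3-methoxyphenyl]prop-2-enoate
Conditions: p-TsOH·H2O (5 mol%), 4 Å MS, toluene, 60 °C, dark
Reagents that add atoms: none
Why: Acid-catalysed E1 elimination: ionisation of the benzylic C4–OMe bond gives a cation stabilised by O1 and the para 7-hydroxyl, and loss of a C3 proton gives the alkene conjugated with the arene; C2 takes no part, both C4 epimers converge, and mild acid, moderate temperature and darkness are chosen to spare the allylic O1–C2 bond and the ferulate alkene.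

Step 7
Reactants: 11 (2R)-chromene silyl ferulate
Product: 12 [(2R)-6-acetyl-7-hydroxy-2-methyl-2H-chromen-2-yl]methyl (E)-3-(4-hydroxy-3-methoxyphenyl)prop-2-enoate
Conditions: TBAF (1.2 equiv), AcOH (1.2 equiv), THF, 0 °C
Reagents that add atoms: none
Why: Fluoride-induced cleavage of an aryl silyl ether driven by Si–F bond formation; buffering with acetic acid keeps phenoxide concentrations low so that the ferulate ester, the chelated 7-phenol and the chromene should stay untouched, and the stereocentre is not involved.

## Compound list

1 | 2,4-dihydroxybenzaldehyde | O=Cc1ccc(O)cc1O | starting material
2 | 5-bromo-2,4-dihydroxybenzaldehyde | O=Cc1cc(Br)c(O)cc1O | intermediate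
3 | 5-(1-ethoxyethenyl)-2,4-dihydroxybenzaldehyde | C=C(OCC)c1cc(C=O)c(O)cc1O | intermediate
4 | 5-acetyl-2,4-dihydroxybenzaldehyde | CC(=O)c1cc(C=O)c(O)cc1O | intermediate
5 | ferulic acid, (E)-3-(4-hydroxy-3-methoxyphenyl)prop-2-enoic acid | COc1cc(/C=C/C(=O)O)ccc1O | starting material
6 | 3-chloro-2-methylprop-1-ene (methallyl chloride) | C=C(C)CCl | starting material
7 | 2-methylprop-2-en-1-yl (E)-3-(4-hydroxy-3-methoxyphenyl)prop-2-enoate | C=C(C)COC(=O)/C=C/c1ccc(O)c(OC)c1 | intermediate
8 | 2-methylprop-2-en-1-yl (E)-3-[4-(tert-butyldimethylsilyloxy)-3-methoxyphenyl]prop-2-enoate | C=C(C)COC(=O)/C=C/c1ccc(O[Si](C)(C)C(C)(C)C)c(OC)c1 | intermediate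
9 | 1-[5-(dimethoxymethyl)-2,4-dihydroxyphenyl]ethan-1-one (dimethyl acetal of 4) | CC(=O)c1cc(C(OC)OC)c(O)cc1O | intermediate
10 | [(2R)-6-acetyl-7-hydroxy-4-methoxy-2-methyl-3,4-dihydro-2H-chromen-2-yl]methyl (E)-3-[4-(tert-butyldimethylsilyloxy)-3-methoxyphenyl]prop-2-enoate, both C4 epimers | COc1cc(/C=C/C(=O)OC[C@@]2(C)CC(OC)c3cc(C(C)=O)c(O)cc3O2)ccc1O[Si](C)(C)C(C)(C)C | intermediate
11 | [(2R)-6-acetyl-7-hydroxy-2-methyl-2H-chromen-2-yl]methyl (E)-3-[4-(tert-butyldimethylsilyloxy)-3-methoxyphenyl]prop-2-enoate | COc1cc(/C=C/C(=O)OC[C@@]2(C)C=Cc3cc(C(C)=O)c(O)cc3O2)ccc1O[Si](C)(C)C(C)(C)C | intermediate
12 | [(2R)-6-acetyl-7-hydroxy-2-methyl-2H-chromen-2-yl]methyl (E)-3-(4-hydroxy-3-methoxyphenyl)prop-2-enoate | COc1cc(/C=C/C(=O)OC[C@@]2(C)C=Cc3cc(C(C)=O)c(O)cc3O2)ccc1O | target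

## Step count and least certain steps

Total: 7 steps. Longest linear sequence: 5 steps (steps 1, 2, 5, 6, 7; the ferulate branch, steps 3 and 4, joins at step 5 and is equally long).

**Step 5 (key step, proposed new method).** Three things may go wrong.
- The catalyst may discriminate poorly between the two alkene faces, because methyl and acyloxymethyl differ only beyond the first atom. The result would be low enantiomeric purity.
- The cycloaddition may be slow, because the allylic ester oxygen lowers the nucleophilicity of the alkene. Self-condensation of the cationic quinone methide could then compete.
- The tertiary cation may be diverted, either by the ester carbonyl or by simple proton loss, before O1 closes the ring.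

The fallback uses known chemistry and gives up catalyst control. It sets out from 4 and 8, which are combined with trimethyl orthoformate under Sc(OTf)3 catalysis in CH2Cl2 at room temperature, the established racemic three-component reaction. This should give the racemic 4-methoxychroman F1. Elimination of methanol with p-TsOH as in step 6 gives the racemic silyl chromene F2. Preparative chromatography on a polysaccharide-based chiral stationary phase then separates the enantiomers, and the (2R)-enantiomer re-enters the route as 11. Half of the material is lost.

**Step 6.** Once the double bond is in place the O1–C2 bond is tertiary and allylic. Acid-induced heterolysis of this bond would erode the enantiomeric purity, and the electron-rich chromene may undergo cationic dimerisation. The fallback forms the alkene under neutral conditions. It sets out from 10, which is treated with benzeneselenol and a catalytic amount of BF3·OEt2 in CH2Cl2 at −40 °C. This is an SN1 exchange at the ionisable benzylic carbon, of the type used to make selenoglycosides from anomeric acetates, and should give the 4-(phenylselanyl)chroman F3. Oxidation with H2O2 and pyridine in CH2Cl2 at 0 °C gives the selenoxide F4. Its syn-elimination towards C3 at or below room temperature returns to the route at 11, without the chromene ever meeting acid.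

**Step 2.** The acidic phenols may protonate the acid-sensitive α-alkoxyvinylstannane (protodestannylation), and oxidative addition of zerovalent palladium into the electron-rich, unprotected bromoresorcinol may be slow. The fallback replaces cross-coupling by electrophilic acylation and bypasses bromide 2. It sets out from 1, which is heated with acetic anhydride and BF3·OEt2 at 80–90 °C. This is a Friedel–Crafts C-acetylation of the kind that takes 4-acyl- and 4-alkoxycarbonylresorcinols to their 6-acetyl derivatives, entering para to the 2-oxygen. The crude product, drawn as the fully O-acetylated 4-acetyl-6-[bis(acetyloxy)methyl]-1,3-phenylene diacetate F5, is hydrolysed with 2 M HCl in THF at 50 °C and comes back to the route at 4.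

## Further compounds

F1 | step 5 | [6-acetyl-7-hydroxy-4-methoxy-2-methyl-3,4-dihydro-2H-chromen-2-yl]methyl (E)-3-[4-(tert-butyldimethylsilyloxy)-3-methoxyphenyl]prop-2-enoate, racemic, all stereoisomers | COc1cc(/C=C/C(=O)OCC2(C)CC(OC)c3cc(C(C)=O)c(O)cc3O2)ccc1O[Si](C)(C)C(C)(C)C
F2 | step 5 | [6-acetyl-7-hydroxy-2-methyl-2H-chromen-2-yl]methyl (E)-3-[4-(tert-butyldimethylsilyloxy)-3-methoxyphenyl]prop-2-enoate, racemic | COc1cc(/C=C/C(=O)OCC2(C)C=Cc3cc(C(C)=O)c(O)cc3O2)ccc1O[Si](C)(C)C(C)(C)C
F3 | step 6 | [(2R)-6-acetyl-7-hydroxy-2-methyl-4-(phenylselanyl)-3,4-dihydro-2H-chromen-2-yl]methyl (E)-3-[4-(tert-butyldimethylsilyloxy)-3-methoxyphenyl]prop-2-enoate, both C4 epimers | COc1cc(/C=C/C(=O)OC[C@@]2(C)CC([Se]c4ccccc4)c3cc(C(C)=O)c(O)cc3O2)ccc1O[Si](C)(C)C(C)(C)C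
F4 | step 6 | [(2R)-6-acetyl-7-hydroxy-2-methyl-4-(phenylseleninyl)-3,4-dihydro-2H-chromen-2-yl]methyl (E)-3-[4-(tert-butyldimethylsilyloxy)-3-methoxyphenyl]prop-2-enoate, mixture of diastereomers | COc1cc(/C=C/C(=O)OC[C@@]2(C)CC([Se](=O)c4ccccc4)c3cc(C(C)=O)c(O)cc3O2)ccc1O[Si](C)(C)C(C)(C)C
F5 | step 2 | 4-acetyl-6-[bis(acetyloxy)methyl]-1,3-phenylene diacetate | CC(=O)Oc1cc(OC(C)=O)c(C(OC(C)=O)OC(C)=O)cc1C(C)=O
A1 | alternative 1 | [(2R)-6-bromo-7-(methoxymethoxy)-2-methyl-4-(4-methylbenzenesulfinyl)-3,4-dihydro-2H-chromen-2-yl]methanol, both C4 epimers, one sulfur configuration (the structures of A1 and A2 do not show the hand of the sulfinyl group) | OC[C@@]1(C)CC(S(=O)c2ccc(C)cc2)c2cc(Br)c(OCOC)cc2O1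
A2 | alternative 1 | 3-[4-bromo-5-(methoxymethoxy)-2-{[(4-methylphenyl)sulfinyl]methyl}phenoxy]-3-methyloxetane, one sulfur configuration | CC1(Oc2cc(OCOC)c(Br)cc2CS(=O)c2ccc(C)cc2)COC1
A3 | alternative 2 | 1-[(2S,3R)-3,7-dihydroxy-2-(hydroxymethyl)-2-methyl-3,4-dihydro-2H-chromen-6-yl]ethan-1-one | OC[C@@]1(C)[C@H](O)Cc2cc(C(C)=O)c(O)cc2O1
A4 | alternative 2 | 1-(2,4-dihydroxy-5-{[(2R,3R)-3-(hydroxymethyl)-3-methyloxiran-2-yl]methyl}phenyl)ethan-1-one | OC[C@@]1(C)O[C@@H]1Cc1cc(C(C)=O)c(O)cc1O
A5 | alternative 3 | 1-[(2R)-7-(methoxymethoxy)-2-{[(4-methoxyphenyl)methoxy]methyl}-2-methyl-2H-chromen-6-yl]ethan-1-one | COc1ccc(COC[C@@]2(C)C=Cc3cc(C(C)=O)c(OCOC)cc3O2)cc1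
A6 | alternative 3 | 1-{4-fluoro-5-[(1Z,3R)-3-hydroxy-4-[(4-methoxyphenyl)methoxy]-3-methylbut-1-en-1-yl]-2-(methoxymethoxy)phenyl}ethan-1-one | COc1ccc(COC[C@](C)(O)/C=C\c2cc(C(C)=O)c(OCOC)cc2F)cc1
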